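Late in a run the ligand balance is what you can count on: a complex with two exchanged has taken two of incoming ligand, and anything else that takes ligand lowers the count. With x and m the charges of incoming ligand and starting complex, the ligand ceiling C = x/(2 m) is the highest share of the charged complex that can end with two exchanged; for epsilon, C = 137%.

| flask | starting complex | incoming ligand | remark | time |
|---|---|---|---|---|
| red | 0.14 M | 0.0819 M | run made earlier |  |
| beta | 0.091 M | 0.0820 M |  | 15 h |
| epsilon | 0.091 M | 0.250 M |  | 15 h |
| alpha | 0.091 M | 0.740 M |  | 15 h |

red run (percent of the starting complex charged)

| time / h | complex with two exchanged / % | side product / % | complex with one exchanged / % | starting complex / % |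
|---|---|---|---|---|
| 0.250 | 0 | 0 | 0.5 | 99.2 |
| 0.833 | 0 | 2.8 | 4.1 | 94.6 |
| 1.33 | 0.7 | 0 | 7.9 | 91.7 |
| 2.00 | 0 | 0 | 10.0 | 87.6 |
| 3.00 | 0 | 2.0 | 12.4 | 84.0 |

(each reading ± 1 percentage point)

- in percentages every species weighs as the starting complex in it: one side product counts as two
- no earlier run changes the charge of incoming ligand; that part of a forecast is a guess

- which of these there is most of at the end, counted by the starting complex in it, beta (starting complex / complex with one exchanged / side product / complex with two exchanged)
- which of these there is most of at the end, counted by the starting complex in it, epsilon (starting complex / complex with one exchanged / side product / complex with two exchanged)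
- which of these there is most of at the end, counted by the starting complex in it, alpha (starting complex / complex with one exchanged / side product / complex with two exchanged)
- the largest of these amounts at the end, in percent of the starting complex charged, beta
- the largest of these amounts at the end, in percent of the starting complex charged, epsilon
- the largest of these amounts at the end, in percent of the starting complex charged, alpha

Set epsilon beside a neighbour flask with the same ligand but 0.23 M of starting complex. They look alike, since ligand is charged above complex in both. Yet the neighbour's ceiling is 54.3%: its ligand pays for double exchange of about half of its complex, while epsilon's pays for all of it. So the balance holds two exchanged in the neighbour to at most 54.3%, and in epsilon it sets no such bound.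

How far each flask gets by the asked time takes a rate. In the red run the starting complex reads 84.0% at 3.00 h; counting one ligand lost for each complex lost, so that both partners fall, the integrated law, first order in each partner, gives from this reading k = 0.833 L mol⁻¹ h⁻¹. With ligand held at its charge, the half-life of starting complex in epsilon is then 3.33 h, short against 15 h, and in alpha it is 1.12 h. The red readings of two exchanged stay within the scatter, so they give no second constant. My own reckoning: beta, with ceiling 45.1% and ligand as limiting reagent, keeps starting complex in the lead, at about 50.8% by the same integrated law; epsilon is a close call between the two exchanged complexes; alpha, with ceiling 407%, goes to two exchanged.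

The forecast says starting complex at 47% (40% to 54%) for beta, complex with one exchanged at 70% (48% to 85%) for epsilon, and complex with one exchanged at 62% (42% to 85%) for alpha, differing from me on alpha: “Double exchange is barely seen, so the second step looks slower, but it is poorly constrained.”

    complex with one exchanged + incoming ligand → leaving ligand + complex with two exchanged (k = 0.490 L mol⁻¹ h⁻¹)
    starting complex + incoming ligand → leaving ligand + complex with one exchanged (k = 0.786 L mol⁻¹ h⁻¹)
    starting complex + complex with one exchanged → side product (k = 0.132 L mol⁻¹ h⁻¹)

Beta ends with starting complex at 51.6%, epsilon with complex with two exchanged at 45.8%, under its ceiling of 137%, and alpha with complex with two exchanged at 95.6%. In epsilon the complex with one exchanged is made 2.42 times as fast as it is used at 3.17 h, but at 15.0 h that ratio stands at 0.501, with 52% of the ligand still there. The neighbour, with its ceiling of 54.3%, ends with complex with one exchanged in the lead and two exchanged at 22.8%, with 16% of its ligand left.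

(The data are calculated from invented constants; the scatter is artificial.)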